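If a molecule of starting material needs a fixed stretch of warm time on its way to target, a recipe is worth the warm time it gives that molecule before the end.

| flask | starting material | coupling partner | temperature | remark | time |
|---|---|---|---|---|---|
| zeta | 44 mM | 1.1 equiv | 15 °C | run made earlier |  |
| eta | 62 mM | 1.1 equiv | 26 °C | run made earlier |  |
| delta | 97 mM | 1.1 equiv | 15 °C | run made earlier |  |
| midnight | 44 mM (fed, over 25 h) | 1.10 equiv | 20 °C | all else is in the flask from the start; the feed brings no volume worth counting | 40 h |
| autumn | 44 mM | 1.10 equiv (fed, over 25 h) |  | the addition at −20 °C, then warmed to 20 °C; the feed brings no volume worth counting | 40 h |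
| winter | 44 mM | 1.10 equiv (fed, over 25 h) | 20 °C | all else is in the flask from the start; the feed brings no volume worth counting | 40 h |
| spring | 44 mM | 1.10 equiv |  | everything together at the start at −20 °C, warmed to 20 °C at 25 h | 40 h |

| run | time / h | target / % | starting material / % |
|---|---|---|---|
| zeta | 2.00 | 0 | 69.0 |
| zeta | 4.00 | 1.1 | 48.1 |
| zeta | 10.0 | 0.5 | 14.6 |
| zeta | 25.0 | 3.9 | 0.6 |
| eta | 2.50 | 1.9 | 9.8 |
| eta | 6.00 | 3.9 | 1.3 |
| eta | 15.0 | 21.1 | 0.7 |
| eta | 30.0 | 32.7 | 0.3 |
| delta | 8.00 | 0 | 17.1 |
| delta | 15.0 | 1.3 | 2.6 |
| delta | 25.0 | 5.5 | 0.1 |
| delta | 30.0 | 7.0 | 0.8 |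

(standard deviation of a reading: 1 percentage point)

* the flask that comes out highest in amount of target, in percent of the starting material charged, or "all alike" when all lie within 1.5 percentage points (midnight / autumn / winter / spring / all alike)
* target at the end, in percent of the starting material charged, midnight
* target at the end, in percent of the starting material charged, autumn
* target at the end, in percent of the starting material charged, winter
* target at the end, in percent of the starting material charged, spring



The runs showed such a stretch, an induction period: in eta at 6.00 h, starting material stood at 1.3 % and target at 3.9 %, yet target later read 32.7 %. I read first-order constants for the loss of starting material, 0.194 /h in zeta and 0.929 /h in eta. Spreading their ratio evenly over the degrees gave my clock factor f = 2.35, the hours at 20 °C that do the work of one hour at 26 °C. I defined the warm age as the mean time a molecule has spent warm, a mean residence time. Dividing it by f gives a time on eta's curve, where I read target between neighbouring readings. I assumed the later steps share this ratio, and I let eta's 62 mM stand for 44 mM.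

Cold first: the same ratio gave starting material a constant of 0.00133 /h at −20 °C, or 3.33 % of it turned over in 25 h, so I counted those hours as none. Autumn and spring then had a warm age of 15.0 h, which read 4.64 %. Feeding the starting material moved its mean arrival to 12.5 h, so midnight had 27.5 h and read 14.8 %. In winter the starting material stood in the flask from the start, and I assumed that feeding the partner cost no time, so winter had its full 40 h and read 22.7 %, my highest.

The forecast, holding that “nothing happens until warming” in autumn and spring, chose winter with 13 % for midnight, 5 % for autumn, 16 % for winter and 5 % for spring, lower than my reckoning for winter and for midnight.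

The flasks gave 22.1 % in winter, 15.8 % in midnight, and 5.89 % in autumn and 5.89 % in spring, so winter came highest.

    starting material → intermediate A (k = 1.00 × 10⁻⁴ /s, Ea = 101 kJ/mol)
    intermediate A → intermediate B (k = 1.20 × 10⁻⁵ /s, Ea = 105 kJ/mol)
    intermediate B → intermediate C (k = 3.80 × 10⁻⁵ /s, Ea = 87.0 kJ/mol)
    coupling partner + intermediate C ⇌ target (K = 17.0 /M, k = 7.70 × 10⁻⁴ /M/s, Ea = 70.0 kJ/mol, ΔH = −22.0 kJ/mol)
    starting material + intermediate A → side product (k = 5.30 × 10⁻⁴ /M/s, Ea = 53.0 kJ/mol)
    (constants at 20 °C)

In autumn at 25.0 h, starting material stood at 98.7 % and intermediate A at 1.24 %; at the end, intermediate A held 48.3 % beside 5.89 % of target. In winter at 25.0 h, starting material stood at 0 %, while intermediate C at 26.5 % met coupling partner at 88.5 % of its own charge. Winter lay 0.60 percentage points below its figure read through f, and autumn 1.3 points above its own.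

Autumn left until 4.0 d has a warm age of 71.0 h, which f turns into 30.2 h on eta's curve, beside eta's last reading of 32.7 % at 30.0 h. That flask gave 28.7 %, 4 points lower.

Readings and results are simulated from invented constants, noise included.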